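0.180 mM min⁻¹ is the pace of target between 10.0 min and 20.0 min, averaged over the earlier runs, whose solid charges range from 1.5 equiv to 3.3 equiv.

the same everywhere: starting material 20 mM; free enzyme 0.0016 mol%

| charge | protic impurity | solid second substrate | remark |
|---|---|---|---|
| north-west | 10 mM | 2.1 equiv | run made earlier |
| south-west | 10 mM | 3.3 equiv | run made earlier |
| north | 15 mM | 1.5 equiv | run made earlier |
| flask | 10.0 mM | 1.50 equiv |  |

| run | time / min | target / % | starting material / % |
|---|---|---|---|
| north-west | 1.33 | 0 | 82 |
| north-west | 4.00 | 3 | 63 |
| north-west | 8.00 | 6 | 47 |
| north-west | 10.0 | 7 | 47 |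
| north-west | 15.0 | 12 | 38 |
| north-west | 20.0 | 18 | 35 |
| south-west | 3.00 | 2 | 66 |
| south-west | 6.00 | 6 | 56 |
| south-west | 10.0 | 8 | 44 |
| south-west | 12.0 | 8 | 39 |
| south-west | 15.0 | 10 | 37 |
| south-west | 20.0 | 16 | 31 |
| north | 2.00 | 1 | 61 |
| north | 5.00 | 7 | 40 |
| north | 10.0 | 9 | 26 |
| north | 15.0 | 11 | 19 |
| north | 20.0 | 17 | 12 |

(each reading ± 1.5 percentage points)

* factor on the rate of making target when 10% of the starting material are converted if free enzyme is charged twice over
* factor on the rate when 10% of the starting material are converted if free enzyme is charged at 1.5 × 10⁻⁴ mol% instead

- the analysis behind the earlier runs scatters by 1.5 percentage points, standard deviation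
- at the start none of the solid second substrate is in solution
- no earlier run changes the charge of free enzyme; that part of a forecast is a guess

We read that pace as the supply: solid dissolving into a pool of second substrate that starts empty, with dissolving as the rate-limiting step. Now the ladder, fastest first. In the flask, 10% conversion comes at 0.544 min; in the north-west run starting material already reads 82% at 1.33 min with target at 0%. Next stands the fill time, the lag of the late target line behind time zero, which the readings put at 1.11 min. In the flask the moment asked about comes sooner than that, so we expect the pool to be still filling then, and we take the rate as the supply times one minus e to the power of minus time over fill time. Longest is the time on the flask's solid: its 30.0 mM equals 167 min at that pace.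

We guess that more enzyme drains the pool sooner: 2 times the enzyme divides the fill time by 2, with the supply and the time of 10% conversion unchanged. Plain proportion is the first answer; putting the new fill time back gives us 1.61 and, for the low charge, 0.116. The forecast says 2 and 0.094, holding that “rate should scale with enzyme”, so ours is lower on the first and higher on the second.

The flask gives 1.65 and 0.113.

    starting material + protic impurity → quenched substrate (k = 0.357 M⁻¹ s⁻¹)
    second substrate + loaded enzyme ⇌ second complex (K = 2480 M⁻¹, k = 41500 M⁻¹ s⁻¹)
    first complex ⇌ loaded enzyme + first product (K = 0.182 M, k = 540 s⁻¹)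
    starting material + free enzyme ⇌ first complex (K = 26.0 M⁻¹, k = 1.05 × 10⁵ M⁻¹ s⁻¹)
    solid second substrate ⇌ second substrate, rate k5*(cs5 - [second substrate]) while solid is left; crystals form when [second substrate] > cs5 (solubility = 6.10 mM, k = 5.26 × 10⁻⁴ s⁻¹)
    second complex → free enzyme + target (k = 1510 s⁻¹)

In the flask, [second substrate] stands at 0.195 mM at 2.00 min and 0.270 mM at 10.0 min. Our fill time puts the full supply at 2.58 times the rate at 10% conversion, and the flask at 70 percent conversion, reached at 23.8 min, runs at 2.7 times that rate.

The earlier runs and the new flask were generated by integration on assumed constants.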